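Birch cannot have turned its lost substrate into target: at 1.00 min its readings show substrate 20.8% and target 28.1%, so 51.1% of the charge stands in neither.

| flask | substrate | remark | time |
|---|---|---|---|
| birch | 0.034 M | run made earlier |  |
| oak | 0.075 M | run made earlier |  |
| flask | 0.050 M |  | 30 min |

- birch (time / min: target / %, substrate / %): 0.250: 19.4, 50.2; 1.00: 28.1, 20.8; 4.00: 19.1, 11.1; 20.0: 5.8, 4.3
- oak (time / min: target / %, substrate / %): 0.250: 15.0, 33.9; 1.00: 20.2, 11.9; 4.00: 13.2, 5.7; 20.0: 3.1, 0

(readings scatter by 1 percentage point)

1. when, up to 30 min, the flask holds most target
2. the amount of target, in percent of the substrate charged, at that time
3. the first time at which target reaches 7.6%, in the same percent, in min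

- in percentages every species weighs as the substrate in it: one self-condensation product counts as two
- for target the crystals are counted in
- as a solid, counted per litre of solution: crystals
- reactions considered so far: substrate <-> target; substrate <-> isomer of the product; substrate -> decomposition product; 2 substrate -> self-condensation product; crystals <-> target

The balance of substrate reads: charged = substrate + target + remainder. Remainder per target, a selectivity factor, reads 1.82 in birch and 3.36 in oak at that time, larger at the larger charge, as a second-order loss beside a first-order making leads one to expect. The split concentration, the charge at which remainder and target stand equal, is the mean of charge over factor in the two runs: 0.0205 M, a reading with their scatter.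

First instants: reciprocal substrate, interpolated in the charge, puts the flask at 42.3% substrate after 0.250 min, a mean decay of 3.44 min⁻¹. Target reaches the level asked once substrate has lost that level times (one + charge ÷ split concentration):

first arrival ≈ 0.0879 min

Middle: both runs read their highest target at 1.00 min. The same interpolation gives the flask 16.1% substrate then, and the balance gives:

target = substrate lost ÷ (one + charge ÷ split concentration) = 24.4%

End: target and substrate fall together, birch reading 5.8% and 4.3% at 20.0 min, with no second maximum in the readings, so the best time stays near 1.00 min.

The forecast, on “second-order self-condensation competing with first-order target formation”, says 0.9 min, 25% and 0.08 min, its peak above this reckoning and its arrival earlier. The flask gives 0.932 min, 25.2% and 0.0773 min.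

    substrate ⇌ target (K = 1.50, k = 0.0200 s⁻¹)
    substrate ⇌ isomer of the product (K = 2.30, k = 0.00140 s⁻¹)
    substrate → decomposition product (k = 1.80 × 10⁻⁵ s⁻¹)
    2 substrate → self-condensation product (k = 0.590 M⁻¹ s⁻¹)
    crystals ⇌ target, rate k5*(cs5 - [target]) while solid is left; crystals form when [target] > cs5 (solubility = 44.0 mM, k = 0.0840 s⁻¹)

In the flask, substrate's first half-life by self-condensation by itself is 0.282 min, about half of the 0.58 min by the forward making of target by itself. At 0.932 min the flask holds 55.2% self-condensation product against 25.2% target.

A neighbour flask is charged with 0.030 M, less than birch's 0.034 M, so the line through the two runs is here extrapolated, not interpolated: with the split concentration it gives 31.5% target at its height. That neighbour flask gives 30.8%.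

The earlier runs and the new flask were computed with constants of no real substance; noise was put on by code.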